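## Structural features

The target is a germacranolide: a ten-membered carbocycle C1–C10 (C14 on C10, C15 on C4) with an α-methylene-γ-butyrolactone (C7–C11(=C13)–C12(=O)–O–C8) trans-fused across C7–C8. The ring carries an E-trisubstituted alkene C1=C10 and a trisubstituted epoxide C4–C5 whose ring bonds C3–C4 and C5–C6 are cis on the oxirane, i.e. the epoxide of a 4Z alkene. Acetates sit on C2 (allylic to C1=C10) and C6. C4, C5, C6, C7 and C8 are five contiguous stereocentres and C2 is isolated; with H-7 α, the oxygens on C2, C4/C5, C6 and C8 are all α (2S,4R,5S,6S,7R,8S). Fragile groups are the methylene lactone (Michael acceptor, base-sensitive), the epoxide next to the transannular C1=C10 alkene (acid-triggered cyclisation), the acetates, and the lactone, which can migrate from O-8 to O-6. The real difficulty is the strained ten-membered ring with one E and one Z-derived unit, plus stereocontrol on a conformationally mobile ring. The key step exploits two features: the oxygenated C6 and C1=C10 are 1,5-related through C7–C8–C9 (a cyclodec-5-en-1-one pattern), and C1–C6 with the Z-configured C4–C5 unit map onto a cyclohexene. The ring is therefore made by anionic oxy-Cope enlargement of a cyclohex-2-enol (ring C1–C6), cleaving C1–C6 and forming C8–C9.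

## Logic of the disconnections

31 to 29 (through 30). The two acetyl C–O bonds are cut, then O-2 is reconnected to silicon. Acetates cannot survive the organometallic, hydride and enolate steps, so they come last. The forward steps need near-neutral desilylation (epoxide, methylene lactone, free 6-OH) and acetylation of both secondary alcohols in one operation.

29 to 26 (through 28 and 27). The C6–H bond is cut twice and the two epoxide C–O bonds once. The target has the epoxide oxygen and O-6 erythro (cis), whereas a hydroxyl-directed epoxidation of a Z-allylic alcohol with 1,3-allylic strain gives threo. The epoxide is therefore placed from the C6 epimer, and C6 is then reset by oxidation and chelation-controlled reduction. The forward sequence needs anti delivery of oxygen in the epoxidation and erythro-selective hydride delivery to the epoxy ketone.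

26 to 25. The C6–H bond is cut. The forward step needs 1,2-reduction of the enone carbonyl beside a methylene lactone, with hydride on the α face.

25 to 22 (through 24 and 23). C11=C13 is cut to formaldehyde and C12 is taken back from lactone to lactol to methyl acetal. Installing the methylene at the aldehyde oxidation level by amine catalysis avoids an ester enolate next to the C6 ketone and needs no extra protecting group. The forward steps need mild acetal hydrolysis and chemoselective oxidation of an allylic lactol.

22 to 19 (key). In one sentence: 22 is made by anionic oxy-Cope ring enlargement of 19. C8–C9 is cut and C1–C6 reconnected. This turns the ten-membered ring, the E alkene and the C8 stereocentre into a cyclohexenol with two alkenyl groups on adjacent carbons. The forward step needs a chair transition state, an enol ether whose oxygen is trans to C6, and survival of a β-oxygenated enolate.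

19 to 16 and 4. The C6–C7 bond is cut to an enone and a cyclic β-bromo enol ether that already holds C7, C8, C11, C12 and the ring oxygen. The forward step needs a non-basic alkenyl metal that adds anti to the isopropenyl group.

4 to 1 (through 2 and 3). The C–Br bond and the enol ether double bond are traced back to a commercial bis-acetal. The forward steps need a single elimination of methanol and bromination on the β-carbon of the enol ether.

16 to 15. The C4=C5 bond is cut (ring-closing metathesis), which opens the cyclohexenone to an acyclic triene-one. The forward step needs the isopropenyl group to stay out of the metathesis.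

15 to 12 (through 14 and 13). The C5–C6 bond (vinyl to acyl carbon) and the O–Si bond are cut. The forward steps need mono-addition of the vinyl nucleophile without epimerising C1.

12 to 8 and 10, then 8 to 5 and 6, and 10 to 9. The C1–C2 bond is cut (aldol), which sets C2 permanently and C1 as a relay stereocentre. The forward step needs α-selective reaction of the dienolate with auxiliary control.

## Other disconnections considered

Alternative 1: The first plan that comes to mind is an intramolecular Nozaki–Hiyama–Kishi/Barbier allylation. It cuts C7–C8 and the lactone C12–O bond: the seco aldehyde/allylic bromide A1 (CrCl2, NiCl2 cat., high dilution) would close the ten-membered ring and lactonise to A2. The chosen plan is preferred for three reasons. The macrocyclisation must close the strained ring end to end and create C7 and C8 in the same event, with only the C6 acetate as a control element. The β,γ-unsaturated aldehyde of A1 is prone to conjugation. The linear precursor needs three stereodefined trisubstituted alkenes built one at a time, whereas the oxy-Cope takes the Z unit from a six-membered ring and the E alkene from a chair transition state.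

Alternative 2: Ring-closing metathesis at C4=C5. The cut gives diene A3, with both side arms on a preformed trans lactone, and the forward key step would give A2. A trisubstituted alkene would have to form in a ten-membered ring next to an acyloxy-bearing carbon. The methylene lactone and the C1=C10 alkene are competing metathesis partners, and Z selectivity and ring closure over oligomerisation are not secured by any structural element. All stereocentres would also have to be built on open chains first.

Alternative 3: [2,3]-Wittig ring contraction. The cut is C6–C7 together with the C13–O bond of a thirteen-membered diallylic ether A4. Base-induced rearrangement would give the ten-membered carbinol A5, with C6–OH and the exocyclic C11=C13 formed at once. The idea is attractive because the methylene group comes for free. However, it still needs a macrocyclic etherification, and it has to distinguish two allylic α-oxy positions (C6 and C13) in the deprotonation. The C6/C7/C8 relationship would come out of a macrocyclic transition state that cannot be predicted with confidence, and C12 would still have to be oxidised. The oxy-Cope plan needs no macrocyclisation at all.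

Key step: step 11

Remark on the chemistry: bromide 4 is used as the racemate, so 19–22 are mixtures of two epimers at the acetal carbon C12 (left undefined in their SMILES); this carbon becomes the lactol carbon in 23 and 24 and the lactone carbonyl in 25. Ten-membered intermediates are named with germacrane numbering (ring C1–C10, C11–C13 on C7, C14 on C10, C15 on C4; α/β with H-7 α). TBS = tert-butyldimethylsilyl, TES = triethylsilyl, PMB = 4-methoxybenzyl.

## Steps

Step 1
Reactants: 1 2,5-dimethoxytetrahydrofuran
Product: 2 2-methoxy-2,3-dihydrofuran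
Conditions: Me3SiOTf (1 equiv), i-Pr2NEt, CH2Cl2, −20 → 23 °C
Reagents that add atoms: none
Why: Silyl-triflate-mediated elimination of one molecule of methanol from a cyclic acetal (acetal to enol ether through the oxocarbenium ion); one equivalent of triflate stops at the mono-enol ether and the second acetal survives as the future C12.

Step 2
Reactants: 2 2-methoxy-2,3-dihydrofuran
Product: 4 4-bromo-2-methoxy-2,3-dihydrofuran (racemic), via dibromide 3 (not isolated)
Conditions: Br2, CH2Cl2, −78 °C; then Et3N, −78 → 23 °C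
Reagents that add atoms: bromine, BrBr
Why: Bromine addition to the enol ether followed by amine-induced loss of HBr through the anomeric bromide regenerates the enol ether with bromine on its β-carbon, the standard entry to β-bromo cyclic enol ethers.

Step 3
Reactants: 5 (R)-4-benzyloxazolidin-2-one; 6 3-methylbut-2-enoyl chloride
Product: 8 (R)-4-benzyl-3-(3-methylbut-2-enoyl)oxazolidin-2-one, via lithium oxazolidinide 7 (not isolated)
Conditions: n-BuLi, THF, −78 °C; then 6, −78 → 0 °C
Reagents that add atoms: none
Why: N-Acylation of the lithiated auxiliary; amine-free conditions avoid vinylketene formation from the unsaturated acid chloride.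

Step 4
Reactants: 9 3-methylbut-3-en-1-ol
Product: 10 3-methylbut-3-enal
Conditions: Dess–Martin periodinane, CH2Cl2, 0 → 23 °C; used at once as a solution
Reagents that add atoms: none
Why: Dess–Martin oxidation; the mild non-aqueous conditions should keep the β,γ-alkene out of conjugation.

Step 5
Reactants: 8 (R)-4-benzyl-3-(3-methylbut-2-enoyl)oxazolidin-2-one; 10 3-methylbut-3-enal
Product: 12 (R)-4-benzyl-3-[(2R,3S)-3-hydroxy-5-methyl-2-(prop-1-en-2-yl)hex-5-enoyl]oxazolidin-2-one, via boron dienolate 11 (not isolated)
Conditions: Bu2BOTf, Et3N, CH2Cl2, −78 → 0 °C; then 10, −78 → 0 °C; pH 7 buffer, MeOH, H2O2, 0 °C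
Reagents that add atoms: none
Why: Evans syn-aldol reaction: γ-deprotonation gives the (Z)-O-boron dienolate, which reacts at its α-carbon through a Zimmerman–Traxler chair; the (R)-benzyl auxiliary fixes (2R,3S), which sets the future C2 permanently and the future C1 as a relay stereocentre.

Step 6
Reactants: 12 (R)-4-benzyl-3-[(2R,3S)-3-hydroxy-5-methyl-2-(prop-1-en-2-yl)hex-5-enoyl]oxazolidin-2-one
Product: 13 (2R,3S)-3-hydroxy-N-methoxy-N,5-dimethyl-2-(prop-1-en-2-yl)hex-5-enamide
Conditions: MeNH(OMe)·HCl, AlMe3, CH2Cl2, −15 → 0 °C; aq. Rochelle salt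
Reagents that add atoms: N,O-dimethylhydroxylamine hydrochloride, CNOC.Cl
Why: Weinreb amide formation by aluminium-amide transamination; the free β-hydroxyl assists acyl transfer and the auxiliary is released without touching the two new stereocentres.

Step 7
Reactants: 13 (2R,3S)-3-hydroxy-N-methoxy-N,5-dimethyl-2-(prop-1-en-2-yl)hex-5-enamide
Product: 14 (2R,3S)-3-TBSO-N-methoxy-N,5-dimethyl-2-(prop-1-en-2-yl)hex-5-enamide
Conditions: TBSOTf, 2,6-lutidine, CH2Cl2, −78 → 0 °C
Reagents that add atoms: tert-butyldimethylsilyl triflate, CC(C)(C)[Si](C)(C)OS(=O)(=O)C(F)(F)F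
Why: Silyl ether formation; O-2 is masked for the Grignard, organocerium and alkoxide steps and cannot undergo retro-aldol cleavage.

Step 8
Reactants: 14 (2R,3S)-3-TBSO-N-methoxy-N,5-dimethyl-2-(prop-1-en-2-yl)hex-5-enamide
Product: 15 (4R,5S)-5-TBSO-7-methyl-4-(prop-1-en-2-yl)octa-1,7-dien-3-one
Conditions: CH2=CHMgBr, THF, −78 → 0 °C; inverse quench into cold 1 M HCl
Reagents that add atoms: vinylmagnesium bromide, C=C[Mg]Br
Why: Weinreb ketone synthesis: mono-addition is secured by N-methoxy chelation, and the inverse acidic quench keeps the liberated hydroxylamine from adding to the new enone.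

Step 9
Reactants: 15 (4R,5S)-5-TBSO-7-methyl-4-(prop-1-en-2-yl)octa-1,7-dien-3-one
Product: 16 (5S,6R)-5-TBSO-3-methyl-6-(prop-1-en-2-yl)cyclohex-2-en-1-one
Conditions: second-generation Grubbs catalyst (5 mol %), CH2Cl2 (0.005 M), 40 °C
Reagents that add atoms: none
Why: Ring-closing metathesis between the vinyl ketone and the methallyl alkene closes the cyclohexenone, so C4=C5 is Z by ring size; the isopropenyl group could only close a four-membered or a tetrasubstituted five-membered ring and should stay out, and the neutral conditions preserve the trans (5S,6R) arrangement.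

Step 10
Reactants: 4 4-bromo-2-methoxy-2,3-dihydrofuran (racemic, 2.5 equiv); 16 (5S,6R)-5-TBSO-3-methyl-6-(prop-1-en-2-yl)cyclohex-2-en-1-one
Product: 19 (1S,5S,6R)-5-TBSO-1-(5-methoxy-4,5-dihydrofuran-3-yl)-3-methyl-6-(prop-1-en-2-yl)cyclohex-2-en-1-ol, via organolithium 17 (not isolated), via organocerium 18 (not isolated)
Conditions: t-BuLi (2 equiv per 4), THF, −78 °C; CeCl3, −78 °C; then 16, −78 °C; aq. NH4Cl
Reagents that add atoms: none
Why: Bromine–lithium exchange, transmetalation to the weakly basic organocerium reagent and 1,2-addition to the enolisable enone; attack anti to the neighbouring isopropenyl group puts the two alkenyl groups trans (both equatorial) and makes C6 of the future ring the carbinol carbon.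

Step 11
Reactants: 19 (1S,5S,6R)-5-TBSO-1-(5-methoxy-4,5-dihydrofuran-3-yl)-3-methyl-6-(prop-1-en-2-yl)cyclohex-2-en-1-ol
Product: 22 2α-TBSO-12-methoxy-8α,12-epoxygermacra-1(10)E,4Z-dien-6-one (H-7α and H-8β), via potassium alkoxide 20 (not isolated), via potassium enolate 21 (not isolated)
Conditions: KN(SiMe3)2, 18-crown-6, THF, −78 → 0 °C; AcOH, −78 °C; then DBU (0.2 equiv), CH2Cl2, 23 °C
Reagents that add atoms: none
Why: Deprotonation gives alkoxide 20, in which the C6–O− bond weakens the allylic C1–C6 bond so that the [3,3]-sigmatropic shift (anionic oxy-Cope rearrangement, the reaction type known for enlarging trans-1,2-dialkenylcyclohex-2-enols to (2Z,6E)-cyclodeca-2,6-dienones) should run below 0 °C; C1–C6 breaks as C8–C9 forms and enolate 21 is the thermodynamic sink. The ten-membered ring is not closed end to end but arises by four-atom enlargement of the cyclohexene (6 → 10) through a chair transition state with both alkenyl groups and C2–OTBS equatorial and O− axial, while the tetrahydrofuran ring is carried through unchanged. C1=C10 must emerge E because C2 is equatorial on the chair (anti to C9), and C4=C5 stays Z because it was a cyclohexene double bond. C8 is set by chirality transfer: the C1 and C6 stereocentres of 19 are sacrificed, and with the enol-ether oxygen held trans to C6 by the five-membered ring (equatorial on the chair) the (1S,6R) configuration of 19 translates into 8S. C7 is set on protonation and DBU equilibration of the epimerisable α-centre to the trans-fused 2,3-dialkyltetrahydrofuran, which should be the more stable fusion on a large ring. The step needs chair over boat, which the all-equatorial trans-dialkenyl arrangement secures, and survival of the β-oxygenated enolate: β-elimination would be a retro-5-endo-trig opening, because the tetrahydrofuran ring locks the C8–O bond near the nodal plane of the enolate.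

Step 12
Reactants: 22 2α-TBSO-12-methoxy-8α,12-epoxygermacra-1(10)E,4Z-dien-6-one
Product: 23 2α-TBSO-12-hydroxy-8α,12-epoxygermacra-1(10)E,4Z-dien-6-one (lactol, both anomers)
Conditions: PPTS (cat.), acetone–H2O (4:1), 23 °C
Reagents that add atoms: water, O
Why: Acid-catalysed hydrolysis of a furanoside-type acetal to the lactol; mild PPTS should leave the silyl ether and the dienone untouched, and both C12 epimers converge.

Step 13
Reactants: 23 2α-TBSO-12-hydroxy-8α,12-epoxygermacra-1(10)E,4Z-dien-6-one
Product: 24 2α-TBSO-12-hydroxy-8α,12-epoxygermacra-1(10)E,4Z,11(13)-trien-6-one (methylene lactol)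
Conditions: 37% aq. CH2O, pyrrolidine (20 mol %), EtCO2H (20 mol %), i-PrOH, 45 °C
Reagents that add atoms: formaldehyde, C=O
Why: Amine-catalysed α-methylenation of an aldehyde (enamine Mannich condensation with formaldehyde, then elimination) acting on the open hydroxy-aldehyde form of the lactol; only C11 is activated, since the ketone α-carbon C7 is tertiary, so C13 is installed without any ester enolate.

Step 14
Reactants: 24 2α-TBSO-12-hydroxy-8α,12-epoxygermacra-1(10)E,4Z,11(13)-trien-6-one
Product: 25 2α-TBSO-6-oxogermacra-1(10)E,4Z,11(13)-trien-12,8α-olide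
Conditions: MnO2, CH2Cl2, 23 °C
Reagents that add atoms: none
Why: MnO2 oxidation of the allylic lactol to the α-methylene-γ-lactone; the only other allylic oxygen (O-2) is silylated.

Step 15
Reactants: 25 2α-TBSO-6-oxogermacra-1(10)E,4Z,11(13)-trien-12,8α-olide
Product: 26 2α-TBSO-6β-hydroxygermacra-1(10)E,4Z,11(13)-trien-12,8α-olide
Conditions: NaBH4, CeCl3·7H2O, MeOH, −78 °C
Reagents that add atoms: none
Why: Luche reduction, 1,2-selective for the enone carbonyl over the methylene lactone; hydride is expected to enter C6 from the α face, anti to the C7–C11 bond of the trans-fused lactone, giving the 6β-alcohol that is needed to steer the epoxidation.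

Step 16
Reactants: 26 2α-TBSO-6β-hydroxygermacra-1(10)E,4Z,11(13)-trien-12,8α-olide
Product: 27 2α-TBSO-4α,5α-epoxy-6β-hydroxygermacra-1(10)E,11(13)-dien-12,8α-olide
Conditions: VO(acac)2 (5 mol %), t-BuOOH, CH2Cl2, 0 → 23 °C
Reagents that add atoms: tert-butyl hydroperoxide, CC(C)(C)OO
Why: Vanadium-catalysed hydroxyl-directed epoxidation: only C4=C5 is allylic to a free hydroxyl, so C1=C10 (silyl ether) and C11=C13 (electron-poor) should be spared; with H-6 eclipsing the Z alkene (1,3-allylic strain with C3) oxygen is delivered from the peripheral face anti to O-6 (threo), the pattern of medium-ring (Z)-cycloalk-2-enols, here the α face, and the concerted transfer sets C4 and C5 with the cis epoxide geometry.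

Step 17
Reactants: 27 2α-TBSO-4α,5α-epoxy-6β-hydroxygermacra-1(10)E,11(13)-dien-12,8α-olide
Product: 28 2α-TBSO-4α,5α-epoxy-6-oxogermacra-1(10)E,11(13)-dien-12,8α-olide
Conditions: Dess–Martin periodinane, pyridine, CH2Cl2, 0 °C
Reagents that add atoms: none
Why: Dess–Martin oxidation to the α,β-epoxy ketone removes the C6 stereocentre that only served to direct the epoxidation; the buffered, non-basic medium protects the β-acyloxy ketone from elimination.

Step 18
Reactants: 28 2α-TBSO-4α,5α-epoxy-6-oxogermacra-1(10)E,11(13)-dien-12,8α-olide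
Product: 29 2α-TBSO-4α,5α-epoxy-6α-hydroxygermacra-1(10)E,11(13)-dien-12,8α-olide
Conditions: Zn(BH4)2, Et2O, −20 °C
Reagents that add atoms: none
Why: Chelation-controlled reduction of an α,β-epoxy ketone: zinc bridges the carbonyl and epoxide oxygens and hydride attacks the face away from the oxirane carbons, which gives the erythro (cis) epoxy alcohol, here 6α-OH; the lactone and its methylene group should be inert to this reagent at low temperature.

Step 19
Reactants: 29 2α-TBSO-4α,5α-epoxy-6α-hydroxygermacra-1(10)E,11(13)-dien-12,8α-olide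
Product: 30 4α,5α-epoxy-2α,6α-dihydroxygermacra-1(10)E,11(13)-dien-12,8α-olide
Conditions: Bu4NF, AcOH (1:1), THF, 0 → 23 °C
Reagents that add atoms: none
Why: Fluoride cleavage of the silyl ether; buffering with AcOH keeps the medium near neutral so that the epoxide, the methylene lactone and the 6-hydroxy lactone (translactonisation) should be left alone.

Step 20
Reactants: 30 4α,5α-epoxy-2α,6α-dihydroxygermacra-1(10)E,11(13)-dien-12,8α-olide
Product: 31 (2S,4R,5S,6S,7R,8S)-2α,6α-diacetoxy-4α,5α-epoxygermacra-1(10)E,11(13)-dien-12,8α-olide (CNP0270851.3)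
Conditions: Ac2O, pyridine, DMAP (cat.), CH2Cl2, 0 → 23 °C
Reagents that add atoms: acetic anhydride, CC(=O)OC(C)=O
Why: DMAP-catalysed acetylation of both secondary alcohols under mild basic conditions; no stereocentre is touched.

## Compound list

1 | 2,5-dimethoxytetrahydrofuran (cis/trans mixture) | COC1CCC(OC)O1 | starting material
2 | 2-methoxy-2,3-dihydrofuran (racemic) | COC1CC=CO1 | intermediate
3 | 2,3-dibromo-5-methoxytetrahydrofuran | COC1CC(Br)C(Br)O1 | intermediate
4 | 4-bromo-2-methoxy-2,3-dihydrofuran (racemic) | COC1CC(Br)=CO1 | intermediate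
5 | (R)-4-benzyloxazolidin-2-one | O=C1N[C@H](Cc2ccccc2)CO1 | starting material
6 | 3-methylbut-2-enoyl chloride | CC(C)=CC(Cl)=O | starting material
7 | lithium (R)-4-benzyl-2-oxooxazolidin-3-ide | [Li+].O=C1[N-][C@H](Cc2ccccc2)CO1 | intermediate
8 | (R)-4-benzyl-3-(3-methylbut-2-enoyl)oxazolidin-2-one | CC(C)=CC(=O)N1C(=O)OC[C@H]1Cc1ccccc1 | intermediate
9 | 3-methylbut-3-en-1-ol | CC(=C)CCO | starting material
10 | 3-methylbut-3-enal | CC(=C)CC=O | intermediate
11 | (R)-4-benzyl-3-[(1Z)-1-(dibutylboranyloxy)-3-methylbuta-1,3-dienyl]oxazolidin-2-one | C=C(C)/C=C(\OB(CCCC)CCCC)N1C(=O)OC[C@H]1Cc1ccccc1 | intermediate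
12 | (R)-4-benzyl-3-[(2R,3S)-3-hydroxy-5-methyl-2-(prop-1-en-2-yl)hex-5-enoyl]oxazolidin-2-one | C=C(C)C[C@H](O)[C@@H](C(C)=C)C(=O)N1C(=O)OC[C@H]1Cc1ccccc1 | intermediate
13 | (2R,3S)-3-hydroxy-N-methoxy-N,5-dimethyl-2-(prop-1-en-2-yl)hex-5-enamide | C=C(C)C[C@H](O)[C@@H](C(C)=C)C(=O)N(C)OC | intermediate
14 | (2R,3S)-3-[(tert-butyldimethylsilyl)oxy]-N-methoxy-N,5-dimethyl-2-(prop-1-en-2-yl)hex-5-enamide | C=C(C)C[C@H](O[Si](C)(C)C(C)(C)C)[C@@H](C(C)=C)C(=O)N(C)OC | intermediate
15 | (4R,5S)-5-[(tert-butyldimethylsilyl)oxy]-7-methyl-4-(prop-1-en-2-yl)octa-1,7-dien-3-one | C=C(C)C[C@H](O[Si](C)(C)C(C)(C)C)[C@@H](C(C)=C)C(=O)C=C | intermediate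
16 | (5S,6R)-5-[(tert-butyldimethylsilyl)oxy]-3-methyl-6-(prop-1-en-2-yl)cyclohex-2-en-1-one (substituents trans) | CC1=CC(=O)[C@H](C(C)=C)[C@@H](O[Si](C)(C)C(C)(C)C)C1 | intermediate
17 | (5-methoxy-4,5-dihydrofuran-3-yl)lithium | [Li]C1=COC(OC)C1 | intermediate
18 | dichloro(5-methoxy-4,5-dihydrofuran-3-yl)cerium | Cl[Ce](Cl)C1=COC(OC)C1 | intermediate
19 | (1S,5S,6R)-5-[(tert-butyldimethylsilyl)oxy]-1-(5-methoxy-4,5-dihydrofuran-3-yl)-3-methyl-6-(prop-1-en-2-yl)cyclohex-2-en-1-ol (OH cis to isopropenyl; both epimers at the acetal carbon) | CC1=C[C@@](O)(C2=COC(OC)C2)[C@H](C(C)=C)[C@@H](O[Si](C)(C)C(C)(C)C)C1 | intermediate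
20 | potassium alkoxide of 19 | CC1=C[C@@]([O-])(C2=COC(OC)C2)[C@H](C(C)=C)[C@@H](O[Si](C)(C)C(C)(C)C)C1.[K+] | intermediate
21 | potassium 2α-TBSO-12-methoxy-8α,12-epoxygermacra-1(10)E,4Z,6-trien-6-olate (C5 and C8 trans on C6=C7; H-8β) | COC1C/C2=C([O-])\C=C(C)/C[C@H](O[Si](C)(C)C(C)(C)C)/C=C(C)/C[C@@H]2O1.[K+] | intermediate
22 | 2α-TBSO-12-methoxy-8α,12-epoxygermacra-1(10)E,4Z-dien-6-one (H-7α, H-8β; both C12 epimers) | COC1C[C@H]2C(=O)\C=C(C)/C[C@H](O[Si](C)(C)C(C)(C)C)/C=C(C)/C[C@@H]2O1 | intermediate
23 | 2α-TBSO-12-hydroxy-8α,12-epoxygermacra-1(10)E,4Z-dien-6-one (lactol, both anomers) | OC1C[C@H]2C(=O)\C=C(C)/C[C@H](O[Si](C)(C)C(C)(C)C)/C=C(C)/C[C@@H]2O1 | intermediate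
24 | 2α-TBSO-12-hydroxy-8α,12-epoxygermacra-1(10)E,4Z,11(13)-trien-6-one (methylene lactol, both anomers) | C=C1C(O)O[C@H]2C/C(C)=C/[C@@H](O[Si](C)(C)C(C)(C)C)C/C(C)=C\C(=O)[C@H]12 | intermediate
25 | 2α-TBSO-6-oxogermacra-1(10)E,4Z,11(13)-trien-12,8α-olide | C=C1C(=O)O[C@H]2C/C(C)=C/[C@@H](O[Si](C)(C)C(C)(C)C)C/C(C)=C\C(=O)[C@H]12 | intermediate
26 | 2α-TBSO-6β-hydroxygermacra-1(10)E,4Z,11(13)-trien-12,8α-olide | C=C1C(=O)O[C@H]2C/C(C)=C/[C@@H](O[Si](C)(C)C(C)(C)C)C/C(C)=C\[C@H](O)[C@H]12 | intermediate
27 | 2α-TBSO-4α,5α-epoxy-6β-hydroxygermacra-1(10)E,11(13)-dien-12,8α-olide | C=C1C(=O)O[C@H]2C/C(C)=C/[C@@H](O[Si](C)(C)C(C)(C)C)C[C@@]3(C)O[C@H]3[C@H](O)[C@H]12 | intermediate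
28 | 2α-TBSO-4α,5α-epoxy-6-oxogermacra-1(10)E,11(13)-dien-12,8α-olide | C=C1C(=O)O[C@H]2C/C(C)=C/[C@@H](O[Si](C)(C)C(C)(C)C)C[C@@]3(C)O[C@H]3C(=O)[C@H]12 | intermediate
29 | 2α-TBSO-4α,5α-epoxy-6α-hydroxygermacra-1(10)E,11(13)-dien-12,8α-olide | C=C1C(=O)O[C@H]2C/C(C)=C/[C@@H](O[Si](C)(C)C(C)(C)C)C[C@@]3(C)O[C@H]3[C@@H](O)[C@H]12 | intermediate
30 | 4α,5α-epoxy-2α,6α-dihydroxygermacra-1(10)E,11(13)-dien-12,8α-olide | C=C1C(=O)O[C@H]2C/C(C)=C/[C@@H](O)C[C@@]3(C)O[C@H]3[C@@H](O)[C@H]12 | intermediate
31 | (2S,4R,5S,6S,7R,8S)-2α,6α-diacetoxy-4α,5α-epoxygermacra-1(10)E,11(13)-dien-12,8α-olide (CNP0270851.3) | C=C1C(=O)O[C@H]2C/C(C)=C/[C@@H](OC(C)=O)C[C@@]3(C)O[C@H]3[C@@H](OC(C)=O)[C@H]12 | target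

## Step count and least certain steps

Total: 20 steps. Longest linear sequence: 17 steps (step 3, or step 4, followed by steps 5–20); steps 1–2 form a two-step branch that joins at step 10.

**Step 11 (key step).** The most likely failures are loss of the β-oxygen from the potassium enolate (ring-opening elimination once the tetrahydrofuran twists out of the enolate plane), leakage through a boat pathway that would erode the C8 configuration, and protonation or equilibration at C7 ending on the cis-fused side. The fallback sets out from 16 and returns at 23, building the ring with the parent vinyl version of the same enlargement and adding the C8 oxygen and the acetal arm afterwards: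
- CH2=CHMgBr/CeCl3 would add to 16 to give (1S,5S,6R)-5-TBSO-1-ethenyl-3-methyl-6-(prop-1-en-2-yl)cyclohex-2-en-1-ol F1.
- KH/18-crown-6 followed by Me3SiCl would give the ring-enlarged silyl enol ether 2α-TBSO-6-(trimethylsilyloxy)-11,12,13-trinorgermacra-1(10)E,4Z,6-triene F2.
- Saegusa–Ito oxidation with Pd(OAc)2 would give the cross-conjugated 2α-TBSO-11,12,13-trinorgermacra-1(10)E,4Z,7E-trien-6-one F3.
- Copper-catalysed conjugate borylation (B2pin2, CuCl, NaOt-Bu, chiral bisphosphine, MeOH) at the less substituted β-carbon C8 would give the 8α-pinacolboronate F4 under ligand control, and NaBO3·4H2O would convert it into the 8α-hydroxy ketone F5.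
- Ethyl vinyl ether and N-bromosuccinimide would give the 8α-(2-bromo-1-ethoxyethoxy) ketone F6.
- Kinetic enolisation with LiN(i-Pr)2 at −78 °C and 5-exo alkylation at C7 would close the 12-ethoxy analogue of 22, F7, which PPTS in aqueous acetone would hydrolyse to 23.

**Step 13.** The open form of 23 is a β-hydroxy ketone and a 1,4-keto aldehyde, so retro-aldol cleavage of C7–C8, dehydration toward a furan, or amine addition to the product enal could compete with the methylenation. The fallback sets out from 23 and returns at 26, making the lactone first and installing the methylene by ester-enolate chemistry after the ketone has been reduced and masked: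
- Ag2CO3 on Celite would give 2α-TBSO-6-oxogermacra-1(10)E,4Z-dien-12,8α-olide F8.
- Luche reduction would give the 6β-hydroxy lactone F9, and Et3SiOTf/2,6-lutidine its 6β-triethylsilyl ether F10.
- LiN(i-Pr)2 then Me2N=CH2+ I− would give the 13-dimethylamino Mannich base F11; MeI followed by NaHCO3 would give the 11(13)-methylene lactone F12.
- PPTS/MeOH would remove the triethylsilyl group to give 26.

**Step 15.** Facial selectivity of hydride delivery is set only by the ring conformation: attack from the β face would give the 6α-alcohol, and some conjugate reduction of the methylene lactone is possible. The fallback sets out from 25 and returns at 26, correcting C6 by substitution. The 6α-alcohol epimer F13 would undergo Mitsunobu inversion (PPh3, DIAD, HCO2H) to the 6β-formate F14, and KHCO3/MeOH would cleave the formate to 26.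

**Step 16.** The oxygen could be delivered syn to the hydroxyl (the small-ring pattern) instead of anti, which would put the epoxide on the β face; some epoxidation of the strained C1=C10 alkene is also possible. The fallback sets out from 26 and returns at 29, so that a syn-directing alcohol is used on purpose and steps 17 and 18 are not needed. Mitsunobu inversion of 26 (PPh3, DIAD, HCO2H) would give the 6α-formate F15, and KHCO3/MeOH would give the 6α-alcohol F13. Its VO(acac)2/t-BuOOH epoxidation, if syn-selective, would give 29 directly.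

## Further compounds

F1 | step 11 | (1S,5S,6R)-5-[(tert-butyldimethylsilyl)oxy]-1-ethenyl-3-methyl-6-(prop-1-en-2-yl)cyclohex-2-en-1-ol | CC1=C[C@@](O)(C=C)[C@H](C(C)=C)[C@@H](O[Si](C)(C)C(C)(C)C)C1
F2 | step 11 | 2α-TBSO-6-(trimethylsilyloxy)-11,12,13-trinorgermacra-1(10)E,4Z,6-triene (C5 and C8 trans) | C1/C(C)=C\C(O[Si](C)(C)C)=C\CC/C(C)=C/[C@H]1O[Si](C)(C)C(C)(C)C
F3 | step 11 | 2α-TBSO-11,12,13-trinorgermacra-1(10)E,4Z,7E-trien-6-one | C1/C(C)=C\C(=O)/C=C/C/C(C)=C/[C@H]1O[Si](C)(C)C(C)(C)C
F4 | step 11 | 2α-TBSO-8α-(4,4,5,5-tetramethyl-1,3,2-dioxaborolan-2-yl)-11,12,13-trinorgermacra-1(10)E,4Z-dien-6-one | C1/C(C)=C\C(=O)C[C@@H](B2OC(C)(C)C(C)(C)O2)C/C(C)=C/[C@H]1O[Si](C)(C)C(C)(C)C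
F5 | step 11 | 2α-TBSO-8α-hydroxy-11,12,13-trinorgermacra-1(10)E,4Z-dien-6-one | C1/C(C)=C\C(=O)C[C@@H](O)C/C(C)=C/[C@H]1O[Si](C)(C)C(C)(C)C
F6 | step 11 | 2α-TBSO-8α-(2-bromo-1-ethoxyethoxy)-11,12,13-trinorgermacra-1(10)E,4Z-dien-6-one (both acetal epimers) | C1/C(C)=C\C(=O)C[C@@H](OC(CBr)OCC)C/C(C)=C/[C@H]1O[Si](C)(C)C(C)(C)C
F7 | step 11 | 2α-TBSO-12-ethoxy-8α,12-epoxygermacra-1(10)E,4Z-dien-6-one (H-7α, H-8β; both C12 epimers) | CCOC1C[C@H]2C(=O)\C=C(C)/C[C@H](O[Si](C)(C)C(C)(C)C)/C=C(C)/C[C@@H]2O1
F8 | step 13 | 2α-TBSO-6-oxogermacra-1(10)E,4Z-dien-12,8α-olide | C1C(=O)O[C@H]2C/C(C)=C/[C@@H](O[Si](C)(C)C(C)(C)C)C/C(C)=C\C(=O)[C@H]12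
F9 | step 13 | 2α-TBSO-6β-hydroxygermacra-1(10)E,4Z-dien-12,8α-olide | C1C(=O)O[C@H]2C/C(C)=C/[C@@H](O[Si](C)(C)C(C)(C)C)C/C(C)=C\[C@H](O)[C@H]12
F10 | step 13 | 2α-TBSO-6β-(triethylsilyloxy)germacra-1(10)E,4Z-dien-12,8α-olide | C1C(=O)O[C@H]2C/C(C)=C/[C@@H](O[Si](C)(C)C(C)(C)C)C/C(C)=C\[C@H](O[Si](CC)(CC)CC)[C@H]12
F11 | step 13 | 2α-TBSO-13-(dimethylamino)-6β-(triethylsilyloxy)germacra-1(10)E,4Z-dien-12,8α-olide (both C11 epimers) | CN(C)CC1C(=O)O[C@H]2C/C(C)=C/[C@@H](O[Si](C)(C)C(C)(C)C)C/C(C)=C\[C@H](O[Si](CC)(CC)CC)[C@H]12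
F12 | step 13 | 2α-TBSO-6β-(triethylsilyloxy)germacra-1(10)E,4Z,11(13)-trien-12,8α-olide | C=C1C(=O)O[C@H]2C/C(C)=C/[C@@H](O[Si](C)(C)C(C)(C)C)C/C(C)=C\[C@H](O[Si](CC)(CC)CC)[C@H]12
F13 | step 15 | 2α-TBSO-6α-hydroxygermacra-1(10)E,4Z,11(13)-trien-12,8α-olide | C=C1C(=O)O[C@H]2C/C(C)=C/[C@@H](O[Si](C)(C)C(C)(C)C)C/C(C)=C\[C@@H](O)[C@H]12
F14 | step 15 | 2α-TBSO-6β-(formyloxy)germacra-1(10)E,4Z,11(13)-trien-12,8α-olide | C=C1C(=O)O[C@H]2C/C(C)=C/[C@@H](O[Si](C)(C)C(C)(C)C)C/C(C)=C\[C@H](OC=O)[C@H]12
F15 | step 16 | 2α-TBSO-6α-(formyloxy)germacra-1(10)E,4Z,11(13)-trien-12,8α-olide | C=C1C(=O)O[C@H]2C/C(C)=C/[C@@H](O[Si](C)(C)C(C)(C)C)C/C(C)=C\[C@@H](OC=O)[C@H]12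
A1 | alternative 1 | methyl (2Z,4R,5Z,8S,9E)-4-acetoxy-2-(bromomethyl)-8-[(tert-butyldimethylsilyl)oxy]-6,10-dimethyl-12-oxododeca-2,5,9-trienoate (C7–C8 seco precursor) | O=CC/C(C)=C/[C@@H](O[Si](C)(C)C(C)(C)C)C/C(C)=C\[C@@H](OC(C)=O)/C=C(\CBr)C(=O)OC
A2 | alternative 1 | 6α-acetoxy-2α-TBSO-germacra-1(10)E,4Z,11(13)-trien-12,8α-olide | C=C1C(=O)O[C@H]2C/C(C)=C/[C@@H](O[Si](C)(C)C(C)(C)C)C/C(C)=C\[C@@H](OC(C)=O)[C@H]12
A3 | alternative 2 | C4–C5 seco diene: trans-α-methylene-γ-butyrolactone with the 1-acetoxyprop-2-enyl arm (C6, C5) on C7 and the (2E)-4-TBSO-2,6-dimethylhepta-2,6-dienyl arm (C9 to C4) on C8, configured as in 31 | C=C1C(=O)O[C@@H](C/C(C)=C/[C@@H](O[Si](C)(C)C(C)(C)C)CC(C)=C)[C@@H]1[C@H](OC(C)=O)C=C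
A4 | alternative 3 | thirteen-membered diallylic ether (O bridging C6 and C13; C7=C11 with C12H2OPMB; 2α- and 8α-TBSO; 1(10)E, 4Z) | O1C/C(COCc2ccc(OC)cc2)=C/[C@@H](O[Si](C)(C)C(C)(C)C)C/C(C)=C/[C@@H](O[Si](C)(C)C(C)(C)C)C/C(C)=C\C1
A5 | alternative 3 | 2α,8α-bis-TBSO-12-(PMB-oxy)germacra-1(10)E,4Z,11(13)-trien-6α-ol | C=C(COCc1ccc(OC)cc1)[C@@H]1[C@@H](O[Si](C)(C)C(C)(C)C)C/C(C)=C/[C@@H](O[Si](C)(C)C(C)(C)C)C/C(C)=C\[C@H]1O
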